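Percent of the D charged per second is the unit I start from, and the cedar run is where I can read it.

| flask | D | Z | J | remark | time |
|---|---|---|---|---|---|
| cedar | 0.11 M | 0.010 M | 17 mM | run made earlier |  |
| green | 0.40 M | 0.0100 M | 25 mM |  | 6.0 min |
| ochre | 0.060 M | 0.0400 M | 12 mM |  | 6.0 min |
| red | 0.10 M | 0.0100 M | 17 mM |  | 6.0 min |
| grey | 0.10 M | 0.0200 M | 4.0 mM |  | 6.0 min |
| amber | 0.10 M | 0.00300 M | 60 mM |  | 6.0 min |

cedar run (percent of the D charged)

| time / s | E / % |
|---|---|
| 25.0 | 4.0 |
| 50.0 | 11.9 |
| 80.0 | 22.6 |
| 90.0 | 26.7 |
| 120 | 36.1 |

(readings scatter by 0.3 percentage points)

* the flasks by amount of E, in percent of the D charged, highest first, at 6.0 min (green / ochre / red / grey / amber)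
* the amount of E, in percent of the D charged of the flask you put first, at 6.0 min
* the amount of E, in percent of the D charged of the flask you put last, at 6.0 min

Between 80.0 s and 120 s of cedar, E gains 14 percentage points in 40.0 s. J comes back out of its step, so I hold cJ at its charge and treat the loss of G to J as pseudo-first-order. I take the G behind that slope to be what remains beside E and the Z charge, 54.8%. That gives the J half-life, the time G needs to halve under J with Z left aside, 1.88 min in cedar, and I scale it inversely with cJ.

Now I turn the question round. By Z charge as a share of D, grey at 20.0% should stand far above ochre at 66.7%. For that to hold, G in grey would have to pass through J well inside 6.0 min. But grey's J half-life is 7.97 min, longer than the time, while ochre's is 2.66 min, shorter. Counting G as present from the start and Z as spent, I reckon E and L together near 32.5% in grey and 26.4% in ochre. So I expect these two flasks close together, not far apart.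

The forecast reads green > amber > red > grey > ochre, with 77% first and 18.5% last, on the ground that “G stays small, a few percent at most”. Here we differ: it sets grey at about 64 as E, and I set grey near 32.5% as E and L together.

The flasks give green > amber > red > ochre > grey.

    D → G (k = 0.0220 /s)
    J + G → J + E (k = 0.450 /M/s)
    E ⇌ L (K = 5.90, k = 0.00190 /s)
    G + Z → Q (k = 0.290 /M/s)

Green leads with 61.9% and grey ends with 25.7%, below ochre's 29.5%. At 6.00 min grey still holds 45.0% of the D charged as G, more than the E beside it. Grey read at 2.50 min holds 63.7% as G, and over the remaining 3.50 min my J half-life of 7.97 min, an estimate read from the cedar readings, reckons 17 points of new E and L. The flask adds 21 points.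

(The numbers in the tables were generated by integration for substances that don't exist; noise was put on by code.)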